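The numbers in the tables were computed on assumed constants; noise was put on by code.

**The gap.** If partner went nowhere but into substrate, each flask's end would be a subtraction. But the spring run took 0.70 equiv and its substrate stopped at 34.2%, not at 30.0%.

all flasks: substrate 1.3 M

| flask | partner | remark | time |
|---|---|---|---|
| spring | 0.70 equiv | run made earlier |  |
| north | 0.950 equiv |  | 8.0 min |
| south-west | 1.10 equiv |  | 8.0 min |

- spring (time / min: substrate / %, mono adduct / %, double product / %): 0.333: 50.8, 47.3, 1.8; 0.667: 41.1, 58.7, 2.1; 1.00: 37.4, 62.6, 0.5; 2.00: 34.4, 64.7, 0.4; 4.00: 34.2, 65.3, 0

(standard deviation of a reading: 0.5 percentage points)

- which of these there is most of at the end, counted by the substrate in it, north (mono adduct / substrate / double product)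
- which of these there is most of at the end, counted by the substrate in it, south-west (mono adduct / substrate / double product)
- the largest of these amounts at the end, in percent of the substrate charged, north
- the largest of these amounts at the end, in percent of the substrate charged, south-west

**The quantity.** Let S be the fraction of substrate left and P the equivalents of partner charged. Partner decomposes first order and adds first order in substrate, so decomposition takes ρ/S of it for each part that adds, where ρ is the decomposition constant over the addition constant times the substrate charge. Integrating until partner is gone gives S = 1 − P − ρ ln S. You can call ρ the loss number, a selectivity factor: 0.0391, read from the final substrate of the spring run.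

**Second way.** Counting the partner lost from the final mono adduct reading instead gives 0.0438. The two readings part by 0.5 percentage points, about the scatter of one reading, so neither is caught cheating, and I carry the first.

**Going round.** I take the end as partner gone, since spring substrate moved by less than the scatter from 2.00 min to 4.00 min, and I count double product as mono adduct, since its spring reading fell to 0%. For north, put S back into the right side, starting from 5.00%: it goes to 16.7%, 12.0%, 13.3% and 12.9%, so mono adduct is 87.1%. For south-west, each round multiplies an error by ρ/S, here above one, so plain rounds swing. Starting from S = ρ, the first round gives 2.68%, the mean with the guess is 3.30%, and the next round gives 3.35%. That makes mono adduct 96.7%.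

**The forecast.** It names mono adduct for north and mono adduct for south-west, at 87% and 96%, and calls double product “a reversible, short-lived reservoir”. Its south-west figure is below mine.

**Result.** Mono adduct leads in north at 87.3% and in south-west at 96.5%.

    substrate + partner → mono adduct (k = 0.0780 /M/s)
    partner + mono adduct ⇌ double product (K = 0.190 /M, k = 0.110 /M/s)
    partner → decomposed reagent (k = 0.00380 /s)

**Further flask.** South-west still held 0.526% of its partner charge at 8.00 min, and at 80.0 min its mono adduct stood at 96.9%. Take the south-west recipe with 0.440 equiv of partner: one round with ρ = 0.0391 gives S = 58.3%. At its end that flask held more substrate, 58.0%, than mono adduct, 42.0%.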